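**Retrosynthetic overview**
1. C17–O is the key disconnection: the allylic acetate goes on last, by C–H oxygenation and acylation of the C8 methyl of methyl (13R)-ent-labd-7-en-15-oate, so the skeleton is built as a plain hydrocarbon ester.
2. Rings A and B form in one enantioselective proton-initiated bicyclization of an acyclic C20 triene ester: ring A closes first (C4–C5), ring B directly after (C9–C10), and loss of H7 leaves the 7,8-olefin.
3. C13 is set on the acyclic chain by copper-catalysed asymmetric conjugate methylation of an E-enoate.
4. The chain comes from (2E,6E)-farnesyl bromide by allyl–allyl coupling and cross-metathesis with methyl acrylate.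

The target is read as an ent-labdane (5R,9S,10R,13R): trans-decalin, C10 methyl α, H5 and H9 β, side chain equatorial. Labdane numbering is used for the bicyclic compounds.

Assumption: (R)-Tol-BINAP (step 3) is taken as the antipode giving the stated sense, from memory and analogy; if a first run shows the opposite, the other antipode is used and nothing else changes. The catalyst in step 4 is used as the enantiomer that delivers the drawn ring configuration.

**Step 1**
Reactants: 1 (2E,6E)-farnesyl bromide; 2 allylmagnesium bromide
Product: 3 (5E,9E)-6,10,14-trimethylpentadeca-1,5,9,13-tetraene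
Conditions: allylMgBr (1.5 equiv, 1 M in Et2O), THF, −20 °C to rt
Reagents that add atoms: none
Why: Copper-free allyl–allyl (Wurtz-type) coupling displaces the primary allylic bromide by SN2 with the olefin geometry kept; no stereocentre is formed.

**Step 2**
Reactants: 3 (5E,9E)-6,10,14-trimethylpentadeca-1,5,9,13-tetraene; 4 methyl acrylate
Product: 5 methyl (2E,6E,10E)-7,11,15-trimethylhexadeca-2,6,10,14-tetraenoate
Conditions: methyl acrylate (3 equiv), second-generation Hoveyda–Grubbs catalyst RuCl2(H2IMes)(=CH-C6H4-2-OiPr) (2 mol%), CH2Cl2, 40 °C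
Reagents that add atoms: none
Why: Olefin cross-metathesis takes the monosubstituted alkene far faster than the trisubstituted ones and gives the E-enoate as the thermodynamic product.

**Step 3**
Reactants: 5 methyl (2E,6E,10E)-7,11,15-trimethylhexadeca-2,6,10,14-tetraenoate
Product: 7 methyl (3R,6E,10E)-3,7,11,15-tetramethylhexadeca-6,10,14-trienoate, via bromomagnesium enolate 6 (not isolated)
Conditions: MeMgBr (4 equiv), CuI (copper monoiodide, 2 mol%), (R)-Tol-BINAP (3 mol%), t-BuOMe, −20 °C; then H2O/aq NH4Cl
Reagents that add atoms: methylmagnesium bromide, C[Mg]Br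
Why: Copper-catalysed asymmetric conjugate addition of a Grignard reagent to an E-enoate; the ligand delivers methyl to the Re face of C3, which sets the future C13 as R, and the isolated olefins are inert.

**Step 4**
Reactants: 7 methyl (3R,6E,10E)-3,7,11,15-tetramethylhexadeca-6,10,14-trienoate
Product: 8 methyl (13R)-ent-labd-7-en-15-oate (5R,9R,10R,13R)
Conditions: IDPi (confined imidodiphosphorimidate Brønsted acid with 3,3′-diaryl-BINOL backbones and N-triflyl groups, the enantiomer that gives 5R,9R,10R; 5 mol%), (CF3)3COH, −20 °C, 48 h; Et3N quench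
Reagents that add atoms: none
Why: Proposed new method: a catalytic enantioselective proton-initiated bicyclization of a simple polyene that ends by proton loss — the confined chiral acid protonates the terminal isopropylidene of 7 held in a chair–chair fold, C4–C5 and C9–C10 form in one anti-addition cascade (Stork–Eschenmoser) that sets C5, C9 and C10 together in the ent sense chosen by the catalyst antipode, and the chiral anion then removes the axial H7 from the C8 cation to give the 7,8-olefin, any exocyclic 8(17) isomer being returned to it by reversible protonation in the fluoroalcohol; the closest known reaction type is the imidodiphosphorimidate-catalysed cyclization of homofarnesol to ambrox, which ends by C–O capture at C8 instead of elimination, and the ring fusion and olefin position match achiral superacid cyclizations of terpenoid polyene esters; C13 is remote and untouched.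

**Step 5**
Reactants: 8 methyl (13R)-ent-labd-7-en-15-oate
Product: 10 methyl (13R)-17-acetoxy-ent-labd-7-en-15-oate (5R,9S,10R,13R; target), via 17-hydroxy ester 9 (not isolated)
Conditions: SeO2 (0.3 equiv), t-BuOOH (2.5 equiv, 5.5 M in decane), CH2Cl2, 0 °C to rt; then pyridine, Ac2O (6 equiv), DMAP (5 mol%), same flask, 0 °C to rt
Reagents that add atoms: tert-butyl hydroperoxide, CC(C)(C)OO; acetic anhydride, CC(=O)OC(C)=O
Why: Riley-type allylic oxidation (ene reaction then [2,3]-sigmatropic shift) goes to the more substituted olefin carbon and there takes the methyl over the hindered C9 methine, and the two allylic shifts return the double bond to 7,8; O-acylation follows, and no stereocentre is touched.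

**Compound list**
1 | (2E,6E)-farnesyl bromide, (2E,6E)-1-bromo-3,7,11-trimethyldodeca-2,6,10-triene | BrC/C=C(\C)CC/C=C(\C)CCC=C(C)C | starting material
2 | allylmagnesium bromide | C=CC[Mg]Br | starting material
3 | (5E,9E)-6,10,14-trimethylpentadeca-1,5,9,13-tetraene | C=CCC/C=C(\C)CC/C=C(\C)CCC=C(C)C | intermediate
4 | methyl acrylate | C=CC(=O)OC | starting material
5 | methyl (2E,6E,10E)-7,11,15-trimethylhexadeca-2,6,10,14-tetraenoate | COC(=O)/C=C/CC/C=C(\C)CC/C=C(\C)CCC=C(C)C | intermediate
6 | bromomagnesium enolate (O-bromomagnesio ketene acetal) of 7 | COC(O[Mg]Br)=C[C@H](C)CC/C=C(\C)CC/C=C(\C)CCC=C(C)C | intermediate (not isolated)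
7 | methyl (3R,6E,10E)-3,7,11,15-tetramethylhexadeca-6,10,14-trienoate | COC(=O)C[C@H](C)CC/C=C(\C)CC/C=C(\C)CCC=C(C)C | intermediate
8 | methyl (13R)-ent-labd-7-en-15-oate, methyl (3R)-3-methyl-5-[(1R,4aR,8aR)-2,5,5,8a-tetramethyl-1,4,4a,5,6,7,8,8a-octahydronaphthalen-1-yl]pentanoate | COC(=O)C[C@H](C)CC[C@@H]1C(C)=CC[C@@H]2C(C)(C)CCC[C@@]12C | intermediate
9 | methyl (13R)-17-hydroxy-ent-labd-7-en-15-oate (5R,9S,10R,13R) | COC(=O)C[C@H](C)CC[C@@H]1C(CO)=CC[C@@H]2C(C)(C)CCC[C@@]12C | intermediate (not isolated)
10 | methyl (13R)-17-acetoxy-ent-labd-7-en-15-oate, methyl (3R)-5-[(1S,4aR,8aR)-2-(acetoxymethyl)-5,5,8a-trimethyl-1,4,4a,5,6,7,8,8a-octahydronaphthalen-1-yl]-3-methylpentanoate | COC(=O)C[C@H](C)CC[C@@H]1C(COC(C)=O)=CC[C@@H]2C(C)(C)CCC[C@@]12C | target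

**Step count**
Total: 5 steps. Longest linear sequence: 5 steps (1 → 3 → 5 → 7 → 8 → 10).

**Steps most likely to fail**

Step 4 (the proposed cyclization). It may give poor control of the ring-system antipode, mixtures of 7,8-, 8,9- and 8(17)-olefins, or monocyclic products. The fallback uses known chemistry, sets out from 7 and comes back at 8. Compound 7 is cyclized with the achiral superacid FSO3H in 2-nitropropane at −78 °C, a known way to the 7,8-unsaturated trans-decalin from polyene esters. Because C13 is already fixed, the two ring antipodes arise as a 1:1 pair of diastereomers, 8 and methyl (5S,9S,10S,13R)-labd-7-en-15-oate F1. They are separated by preparative chromatography on a chiral stationary phase (amylose tris(3,5-dimethylphenylcarbamate), supercritical CO2/MeOH), and 8 goes on to step 5. Half of the material is lost.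

Step 5 (allylic oxygenation). Oxidation may also occur at C6 or run on to the 17-aldehyde, and the one-flask acylation may be untidy. The fallback sets out from 8 and comes back at 10. Ene-type chlorination with Ca(OCl)2 and solid CO2 in CH2Cl2/H2O at 0 °C (HOCl formed in the flask) adds chlorine at C7 on the face opposite the C10 methyl and moves the double bond out, giving methyl (5R,7S,9S,10R,13R)-7-chlorolabd-8(17)-en-15-oate F2. KOAc with Pd(PPh3)4 (zerovalent palladium, 3 mol%) in THF at 50 °C then gives 10 through an allylpalladium intermediate: acetate enters at the unhindered C17 terminus, which is also the thermodynamic allylic isomer. The C–O bond is then made by substitution instead of C–H oxidation.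

Step 3 (asymmetric methylation). MeMgBr is the least reactive Grignard reagent in this reaction, and the ee at C13 cannot be raised later. The fallback sets out from 1 and comes back at 7. The dianion of methyl acetoacetate (NaH, then n-BuLi, THF, 0 °C) is alkylated with 1 to give methyl (6E,10E)-7,11,15-trimethyl-3-oxohexadeca-6,10,14-trienoate F3. NaH and ClP(O)(OEt)2 in Et2O at 0 °C give the enol phosphate methyl (2Z,6E,10E)-3-(diethoxyphosphoryloxy)-7,11,15-trimethylhexadeca-2,6,10,14-tetraenoate F4. Me2CuLi in Et2O at −78 °C replaces phosphate by methyl with retention and gives methyl (2E,6E,10E)-3,7,11,15-tetramethylhexadeca-2,6,10,14-tetraenoate F5. Copper hydride conjugate reduction (Cu(OAc)2, the DTBM-SEGPHOS antipode that delivers hydride to the Si face of C3, polymethylhydrosiloxane, t-BuOH, toluene, 0 °C) then gives 7. The stereocentre is set by C–H instead of C–C bond formation, and the route becomes one step longer.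

**Further compounds**
F1 | step 4 | methyl (5S,9S,10S,13R)-labd-7-en-15-oate | COC(=O)C[C@H](C)CC[C@H]1C(C)=CC[C@H]2C(C)(C)CCC[C@]12C
F2 | step 5 | methyl (5R,7S,9S,10R,13R)-7-chlorolabd-8(17)-en-15-oate | COC(=O)C[C@H](C)CC[C@@H]1C(=C)[C@@H](Cl)C[C@@H]2C(C)(C)CCC[C@@]12C
F3 | step 3 | methyl (6E,10E)-7,11,15-trimethyl-3-oxohexadeca-6,10,14-trienoate | COC(=O)CC(=O)CC/C=C(\C)CC/C=C(\C)CCC=C(C)C
F4 | step 3 | methyl (2Z,6E,10E)-3-(diethoxyphosphoryloxy)-7,11,15-trimethylhexadeca-2,6,10,14-tetraenoate | COC(=O)/C=C(\OP(=O)(OCC)OCC)CC/C=C(\C)CC/C=C(\C)CCC=C(C)C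
F5 | step 3 | methyl (2E,6E,10E)-3,7,11,15-tetramethylhexadeca-2,6,10,14-tetraenoate | COC(=O)/C=C(\C)CC/C=C(\C)CC/C=C(\C)CCC=C(C)C
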